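**Strategy.** The 1,2-dioxane ring of plakortolide H holds its O1–O2 unit between C7a–H and the quaternary C3 (furo[3,2-c][1,2]dioxine numbering), a 1,4-relationship across C7a–C4a–C4–C3. With a C4a=C4 double bond added, this ring is the retron of a singlet-oxygen [4+2] cycloaddition. The key step therefore joins O2 to C3 and O1 to C7a in one suprafacial operation on an open-chain (3E,5E)-4,6-dimethyl-3,5-dienamide carrying a vinyl bromide handle and a chiral amide; the diene geometry sets the C3/C7a relationship. The ring alkene then takes up the amide oxygen in an iodolactonisation that builds C4a and expels the auxiliary, and a Negishi coupling adds the side chain last.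

Key step: step 9

Assumption: the cycloaddition is not expected to be biased by the remote (S)-1-phenylethyl group, so the single enantiomer rests on the two auxiliary diastereomers formed in step 9 being separable by chromatography or crystallisation. Ring positions of bicyclic compounds follow furo[3,2-c][1,2]dioxine numbering (O1, O2, C3, C4, C4a, O5, C6, C7, C7a).

Step 1
Reactants: 1 prop-2-yn-1-ol
Product: 3 (E)-3-bromo-2-methylprop-2-en-1-ol, via alkenylalane 2 (not isolated)
Conditions: Me3Al (3 equiv), Cp2ZrCl2 (0.25 equiv), CH2Cl2, 0 °C → rt; then NBS, THF, −30 → 0 °C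
Reagents that add atoms: trimethylaluminium C[Al](C)C; N-bromosuccinimide O=C1CCC(=O)N1Br
Why: Zirconium-catalysed Negishi carboalumination adds methyl and aluminium syn across the alkyne with methyl on the internal carbon, and bromodealumination with retention should give the E vinyl bromide.

Step 2
Reactants: 3 (E)-3-bromo-2-methylprop-2-en-1-ol
Product: 4 (E)-1,3-dibromo-2-methylprop-1-ene
Conditions: CBr4, PPh3, CH2Cl2, 0 °C
Reagents that add atoms: carbon tetrabromide BrC(Br)(Br)Br
Why: Appel bromination converts the primary allylic alcohol into the bromide under neutral conditions without touching the vinylic bromide or the alkene geometry.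

Step 3
Reactants: 4 (E)-1,3-dibromo-2-methylprop-1-ene; 5 ethynylmagnesium bromide
Product: 6 (E)-5-bromo-4-methylpent-4-en-1-yne
Conditions: CuBr·SMe2 (10 mol %), THF, −20 → 0 °C
Reagents that add atoms: none
Why: Copper-catalysed SN2 coupling of the alkynyl Grignard reagent should occur only at the allylic C–Br bond, the vinylic C–Br bond being inert, to give the skipped enyne.

Step 4
Reactants: 7 pent-3-yn-1-ol
Product: 8 tert-butyldimethyl(pent-3-yn-1-yloxy)silane
Conditions: TBSCl, imidazole, CH2Cl2, rt
Reagents that add atoms: tert-butyldimethylsilyl chloride CC(C)(C)[Si](C)(C)Cl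
Why: Standard silylation masks the hydroxyl group so that the regiochemistry of the next step is governed by sterics alone.

Step 5
Reactants: 8 tert-butyldimethyl(pent-3-yn-1-yloxy)silane
Product: 10 (E)-tert-butyl[(4-iodopent-3-en-1-yl)oxy]dimethylsilane, via alkenylzirconocene chloride 9 (not isolated)
Conditions: Cp2Zr(H)Cl (1.5 equiv), THF, rt then 50 °C; I2, 0 °C
Reagents that add atoms: iodine II
Why: Hydrozirconation adds H and Zr syn and, after equilibration with excess Cp2Zr(H)Cl, should place zirconium on the less hindered methyl-bearing carbon, so that iododezirconation with retention gives the E 2-iodoalkene.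

Step 6
Reactants: 10 (E)-tert-butyl[(4-iodopent-3-en-1-yl)oxy]dimethylsilane
Product: 13 (E)-4-iodopent-3-enoic acid, via (E)-4-iodopent-3-en-1-ol 11 (not isolated), via (E)-4-iodopent-3-enal 12 (not isolated)
Conditions: CrO3, H2SO4, H2O/acetone, 0 °C
Reagents that add atoms: water O
Why: Jones oxidation in aqueous acid cleaves the primary silyl ether and oxidises the alcohol through the aldehyde hydrate to the β,γ-unsaturated acid, conditions that the vinyl iodide should tolerate.

Step 7
Reactants: 13 (E)-4-iodopent-3-enoic acid; 14 (S)-1-phenylethylamine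
Product: 15 (E)-4-iodo-N-[(1S)-1-phenylethyl]pent-3-enamide
Conditions: EDC·HCl, HOBt, CH2Cl2, 0 °C → rt
Reagents that add atoms: none
Why: Carbodiimide amide coupling through the HOBt ester attaches the enantiopure amine without added base that could move the β,γ-double bond into conjugation.

Step 8
Reactants: 6 (E)-5-bromo-4-methylpent-4-en-1-yne; 15 (E)-4-iodo-N-[(1S)-1-phenylethyl]pent-3-enamide
Product: 17 (3E,5E,8E)-9-bromo-4,6,8-trimethyl-N-[(1S)-1-phenylethyl]nona-3,5,8-trienamide, via alkenylalane 16 (not isolated)
Conditions: 6, Me3Al (2.5 equiv), Cp2ZrCl2 (0.3 equiv), ClCH2CH2Cl, rt; then 15 (pre-treated with Me3Al, 1 equiv), ZnCl2 (0.5 equiv), Pd(PPh3)4 (5 mol %), THF, rt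
Reagents that add atoms: trimethylaluminium C[Al](C)C
Why: Negishi carboalumination of the terminal alkyne (syn, methyl on the internal carbon) gives the E alkenylalane, which after transmetalation to zinc should undergo palladium-catalysed Negishi cross-coupling with retention at both partners, zerovalent palladium inserting into the C–I bond of 15 much faster than into either C–Br bond.

Step 9
Reactants: 17 (3E,5E,8E)-9-bromo-4,6,8-trimethyl-N-[(1S)-1-phenylethyl]nona-3,5,8-trienamide
Product: 18 2-[(3S,6R)-6-[(2E)-3-bromo-2-methylprop-2-en-1-yl]-4,6-dimethyl-3,6-dihydro-1,2-dioxin-3-yl]-N-[(1S)-1-phenylethyl]acetamide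
Conditions: O2, tetraphenylporphyrin (1 mol %), visible light, CH2Cl2, −30 °C; chromatography on silica
Reagents that add atoms: dioxygen O=O
Why: Singlet oxygen, made by sensitised energy transfer, adds as a 2π partner across the s-cis C3=C4–C5=C6 diene of 17 in a suprafacial [4+2] cycloaddition (the oxygen counterpart of a Diels–Alder reaction), so that the O–C bond to the fully substituted C6 and the O–C bond to C3 form together and close the six-membered 3,6-dihydro-1,2-dioxine ring by cycloaddition in one operation. Both new stereocentres arise here, and because the outside substituents of the (3E,5E)-diene (the CH2C(O)N arm on C3 and the bromoallyl group on C6) must end on the same face, the relative configuration (3S,6R or 3R,6S, never a trans pair) is fixed by the alkene geometry set in steps 5 and 8. The remote (S)-1-phenylethyl group is not expected to distinguish the two diene faces, so both auxiliary diastereomers should form and 18 is the one taken on after separation from its (3R,6S) isomer. The step needs the [4+2] mode to win over the Schenck ene reaction at the allylic C–H bonds: the methyl group on C4 clashes with the inside methyl group on C6 in the s-trans conformer and so raises the s-cis population, both methyl groups raise the electron density of the diene, low temperature favours the more ordered cycloaddition, and the bromine-bearing C8=C9 alkene is too electron-poor to react.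

Step 10
Reactants: 18 2-[(3S,6R)-6-[(2E)-3-bromo-2-methylprop-2-en-1-yl]-4,6-dimethyl-3,6-dihydro-1,2-dioxin-3-yl]-N-[(1S)-1-phenylethyl]acetamide
Product: 20 (3R,4S,4aR,7aS)-3-[(2E)-3-bromo-2-methylprop-2-en-1-yl]-4-iodo-3,4a-dimethyltetrahydrofuro[3,2-c][1,2]dioxin-6(7H)-one, via iminolactone 19 (not isolated)
Conditions: I2 (3 equiv), NaHCO3, THF/H2O, 0 °C → rt, dark
Reagents that add atoms: iodine II; water O
Why: Iodolactonisation of an unsaturated amide: the reversibly formed iodonium ion on the ring alkene is opened 5-exo by the amide oxygen at the tertiary carbon from the face of the two-atom tether (only cis-fusion is possible, which sets C4a with O5 syn to C7 and iodine anti at C4), and hydrolysis of the iminium ether gives the lactone and releases the auxiliary.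

Step 11
Reactants: 20 (3R,4S,4aR,7aS)-3-[(2E)-3-bromo-2-methylprop-2-en-1-yl]-4-iodo-3,4a-dimethyltetrahydrofuro[3,2-c][1,2]dioxin-6(7H)-one
Product: 21 (3R,4aS,7aS)-3-[(2E)-3-bromo-2-methylprop-2-en-1-yl]-3,4a-dimethyltetrahydrofuro[3,2-c][1,2]dioxin-6(7H)-one
Conditions: Bu3SnH (1.1 equiv), Et3B (0.2 equiv), air, toluene, 0 °C
Reagents that add atoms: none
Why: Radical chain dehalogenation, in which the stannyl radical should abstract iodine from the alkyl C–I bond far faster than bromine from the vinylic C–Br bond and the C4 radical, held in the ring at a poor angle for attack on the neighbouring O–O bond, should be intercepted by Bu3SnH before it can fragment the peroxide, leaving C3, C4a and C7a unchanged.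

Step 12
Reactants: 22 hex-5-yn-1-ol
Product: 23 hex-5-ynal
Conditions: Dess–Martin periodinane, CH2Cl2, rt
Reagents that add atoms: none
Why: Dess–Martin oxidation stops at the aldehyde and leaves the terminal alkyne untouched.

Step 13
Reactants: 23 hex-5-ynal; 24 diethyl benzylphosphonate
Product: 25 [(1E)-hept-1-en-6-yn-1-yl]benzene
Conditions: NaH, THF, 0 °C → rt
Reagents that add atoms: none
Why: Horner–Wadsworth–Emmons olefination with the benzylphosphonate anion should give the E styrene through the thermodynamically preferred anti elimination pathway.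

Step 14
Reactants: 25 [(1E)-hept-1-en-6-yn-1-yl]benzene; 21 (3R,4aS,7aS)-3-[(2E)-3-bromo-2-methylprop-2-en-1-yl]-3,4a-dimethyltetrahydrofuro[3,2-c][1,2]dioxin-6(7H)-one
Product: 28 plakortolide H, via alkenylzirconocene chloride 26 (not isolated), via alkenylzinc chloride 27 (not isolated)
Conditions: 25 (1.3 equiv), Cp2Zr(H)Cl (1.2 equiv), THF, rt; ZnCl2 (1.3 equiv), 0 °C; then 21, Pd(PPh3)4 (5 mol %), THF, rt
Reagents that add atoms: none
Why: Hydrozirconation of the terminal alkyne (syn, zirconium terminal, faster than addition to the disubstituted styrene alkene), transmetalation to zinc and Negishi cross-coupling with retention of both alkene geometries should form the E,E-diene under neutral conditions that spare lactone and peroxide.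

**Compound list**

1 | prop-2-yn-1-ol | C#CCO | starting material
2 | dimethylaluminium (E)-3-(dimethylalumanyl)-2-methylprop-2-en-1-olate | C[Al](C)OC/C(C)=C/[Al](C)C | intermediate
3 | (E)-3-bromo-2-methylprop-2-en-1-ol | OC/C(C)=C/Br | intermediate
4 | (E)-1,3-dibromo-2-methylprop-1-ene | BrC/C(C)=C/Br | intermediate
5 | ethynylmagnesium bromide | C#C[Mg]Br | starting material
6 | (E)-5-bromo-4-methylpent-4-en-1-yne | C#CC/C(C)=C/Br | intermediate
7 | pent-3-yn-1-ol | CC#CCCO | starting material
8 | tert-butyldimethyl(pent-3-yn-1-yloxy)silane | CC#CCCO[Si](C)(C)C(C)(C)C | intermediate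
9 | chlorobis(cyclopentadienyl)[(2E)-5-(tert-butyldimethylsilyloxy)pent-2-en-2-yl]zirconium | C/C(=C\CCO[Si](C)(C)C(C)(C)C)[Zr](Cl)(C1C=CC=C1)C1C=CC=C1 | intermediate
10 | (E)-tert-butyl[(4-iodopent-3-en-1-yl)oxy]dimethylsilane | C/C(I)=C\CCO[Si](C)(C)C(C)(C)C | intermediate
11 | (E)-4-iodopent-3-en-1-ol | C/C(I)=C\CCO | intermediate
12 | (E)-4-iodopent-3-enal | C/C(I)=C\CC=O | intermediate
13 | (E)-4-iodopent-3-enoic acid | C/C(I)=C\CC(=O)O | intermediate
14 | (S)-1-phenylethylamine | C[C@H](N)c1ccccc1 | starting material
15 | (E)-4-iodo-N-[(1S)-1-phenylethyl]pent-3-enamide | C/C(I)=C\CC(=O)N[C@@H](C)c1ccccc1 | intermediate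
16 | [(1E,4E)-5-bromo-2,4-dimethylpenta-1,4-dien-1-yl]dimethylalumane | C[Al](C)/C=C(C)/C/C(C)=C/Br | intermediate
17 | (3E,5E,8E)-9-bromo-4,6,8-trimethyl-N-[(1S)-1-phenylethyl]nona-3,5,8-trienamide | O=C(C/C=C(C)/C=C(C)/C/C(C)=C/Br)N[C@@H](C)c1ccccc1 | intermediate
18 | 2-[(3S,6R)-6-[(2E)-3-bromo-2-methylprop-2-en-1-yl]-4,6-dimethyl-3,6-dihydro-1,2-dioxin-3-yl]-N-[(1S)-1-phenylethyl]acetamide | O=C(C[C@@H]1OO[C@](C)(C/C(C)=C/Br)C=C1C)N[C@@H](C)c1ccccc1 | intermediate
19 | (3R,4S,4aR,7aS)-3-[(2E)-3-bromo-2-methylprop-2-en-1-yl]-4-iodo-3,4a-dimethyl-N-[(1S)-1-phenylethyl]tetrahydrofuro[3,2-c][1,2]dioxin-6(7H)-imine (formed as its hydroiodide) | C/C(=C\Br)C[C@]1(C)[C@@H](I)[C@]2(C)OC(=N[C@@H](C)c3ccccc3)C[C@@H]2OO1 | intermediate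
20 | (3R,4S,4aR,7aS)-3-[(2E)-3-bromo-2-methylprop-2-en-1-yl]-4-iodo-3,4a-dimethyltetrahydrofuro[3,2-c][1,2]dioxin-6(7H)-one | C/C(=C\Br)C[C@]1(C)[C@@H](I)[C@]2(C)OC(=O)C[C@@H]2OO1 | intermediate
21 | (3R,4aS,7aS)-3-[(2E)-3-bromo-2-methylprop-2-en-1-yl]-3,4a-dimethyltetrahydrofuro[3,2-c][1,2]dioxin-6(7H)-one | C/C(=C\Br)C[C@]1(C)C[C@]2(C)OC(=O)C[C@@H]2OO1 | intermediate
22 | hex-5-yn-1-ol | C#CCCCCO | starting material
23 | hex-5-ynal | C#CCCCC=O | intermediate
24 | diethyl benzylphosphonate | CCOP(=O)(Cc1ccccc1)OCC | starting material
25 | [(1E)-hept-1-en-6-yn-1-yl]benzene | C#CCCC/C=C/c1ccccc1 | intermediate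
26 | chlorobis(cyclopentadienyl)[(1E,6E)-7-phenylhepta-1,6-dien-1-yl]zirconium | Cl[Zr](/C=C/CCC/C=C/c1ccccc1)(C1C=CC=C1)C1C=CC=C1 | intermediate
27 | chloro[(1E,6E)-7-phenylhepta-1,6-dien-1-yl]zinc | Cl[Zn]/C=C/CCC/C=C/c1ccccc1 | intermediate
28 | plakortolide H, (3R,4aS,7aS)-3,4a-dimethyl-3-[(2E,4E,9E)-2-methyl-10-phenyldeca-2,4,9-trien-1-yl]tetrahydrofuro[3,2-c][1,2]dioxin-6(7H)-one | C/C(=C\C=C\CCC/C=C/c1ccccc1)C[C@]1(C)C[C@]2(C)OC(=O)C[C@@H]2OO1 | target

**Totals**

Total step count: 14. Longest linear sequence: 9 steps (7 → 8 → 10 → 13 → 15 → 17 → 18 → 20 → 21 → 28).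

**Steps most likely to fail**

Step 9. The process at risk is periselectivity: singlet oxygen may abstract allylic hydrogen in the ene mode (at C2, C7 or the two methyl groups of the diene) instead of closing the ring, because the methyl group on C6 sits inside the s-cis diene. The fallback sets out from 17 and comes back to the route at 18. The diene is oxygenated with ground-state oxygen under electron-transfer catalysis by the aminium salt (4-BrC6H4)3N SbCl6 at 5 mol % in CH2Cl2 at −78 °C. This diene radical-cation chain process is known to give 1,2-dioxenes from dienes that give ene products with singlet oxygen. The cis relationship at C3/C6 would then rest on the ring-closing step of the peroxyl radical cation. The fallback makes no new compound, so its entry below is F0.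

Step 14. The process at risk is reductive cleavage of the O–O bond by zerovalent palladium, free phosphine or the organozinc, or attack of residual zirconium hydride on the lactone, before the cross-coupling is complete. The fallback sets out from 25 and comes back to the route at 28. Enyne 25 is hydroborated with pinacolborane (Cp2Zr(H)Cl 10 mol %, Et3N, rt → 40 °C) to 4,4,5,5-tetramethyl-2-[(1E,6E)-7-phenylhepta-1,6-dien-1-yl]-1,3,2-dioxaborolane F1, which is isolated. Boronate F1 is then joined to bromide 21 by Suzuki–Miyaura coupling with Pd(dppf)Cl2 and K3PO4 in THF/H2O at rt. This avoids both the organozinc and any hydride carry-over, and the coupling of boronate F1 gives 28 directly.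

Step 11. The process at risk is loss of chemoselectivity in the radical chain, with the stannyl radical also abstracting the vinylic bromine and destroying the coupling handle. The fallback sets out from 20 and comes back to the route at 28 with the order of the last two operations reversed. Iodolactone 20 is first coupled with alkenylzinc chloride 27 under the conditions of step 14; zerovalent palladium should insert into the vinylic C–Br bond far faster than into the hindered secondary C–I bond. This gives (3R,4S,4aR,7aS)-4-iodo-3,4a-dimethyl-3-[(2E,4E,9E)-2-methyl-10-phenyldeca-2,4,9-trien-1-yl]tetrahydrofuro[3,2-c][1,2]dioxin-6(7H)-one F2. Treatment with Bu3SnH, Et3B and air then removes the iodine at a stage where no vinylic halide is left, so that 28 is reached from iodide F2.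

**Further compounds**

F0 | step 9 | none | none
F1 | step 14 | 4,4,5,5-tetramethyl-2-[(1E,6E)-7-phenylhepta-1,6-dien-1-yl]-1,3,2-dioxaborolane | CC1(C)OB(/C=C/CCC/C=C/c2ccccc2)OC1(C)C
F2 | step 11 | (3R,4S,4aR,7aS)-4-iodo-3,4a-dimethyl-3-[(2E,4E,9E)-2-methyl-10-phenyldeca-2,4,9-trien-1-yl]tetrahydrofuro[3,2-c][1,2]dioxin-6(7H)-one | C/C(=C\C=C\CCC/C=C/c1ccccc1)C[C@]1(C)[C@@H](I)[C@]2(C)OC(=O)C[C@@H]2OO1
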